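(The numbers in the tables were computed with constants of no real substance, and the scatter is random.)

I decided to keep the books on the partner, because the alpha flask holds 0.0800 M of it, less than its 0.250 M of starting material, which makes partner the limiting reagent there. What to watch at 29 min is how far the target stands below its ceiling of 32.0% of the starting material.

| flask | starting material | partner | free catalyst | target | time |
|---|---|---|---|---|---|
| zeta | 0.250 M | 0.200 M | 0.00500 M |  |  |
| epsilon | 0.250 M | 0.200 M | 0.00250 M |  |  |
| gamma | 0.250 M | 0.200 M | 0.00500 M | 0.120 M |  |
| alpha | 0.250 M | 0.0800 M | 0.00500 M |  | 29 min |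

| run | time / min | [target] / M |
|---|---|---|
| zeta run | 1.2 | 0.0098 |
| zeta run | 2.2 | 0.0205 |
| zeta run | 4.2 | 0.0378 |
| zeta run | 8.0 | 0.0699 |
| zeta run | 15 | 0.1236 |
| zeta run | 29 | 0.1926 |
| epsilon run | 1.2 | 0.0053 |
| epsilon run | 2.2 | 0.0102 |
| epsilon run | 4.2 | 0.0179 |
| epsilon run | 8.0 | 0.0353 |
| epsilon run | 15 | 0.0654 |
| epsilon run | 29 | 0.1176 |
| gamma run | 1.2 | 0.1303 |
| gamma run | 2.2 | 0.1393 |
| gamma run | 4.2 | 0.1559 |
| gamma run | 8.0 | 0.1891 |
| gamma run | 15 | 0.2429 |
| gamma run | 29 | 0.3143 |

(each reading ± 8 × 10⁻⁴ M)

- Overall: starting material + partner -> target, with free catalyst as catalyst.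
- Constant volume, constant temperature.
- Bound and free are read together.
- An order is taken over about fifteen percent of the charge, up and down.

- apparent order in [free catalyst] of the starting rate, round the charge of the zeta run (the rate where two percent of its starting material have turned into target)
- target in the alpha run at 29 min, as a share of the starting material charged

The epsilon run had half the catalyst of the zeta run, and by 8.0 min it had made 0.0353 M of target against 0.0699 M in zeta. In logarithms:

order = log(target ratio) / log(catalyst ratio) = 0.986

So I took the speed as proportional to the catalyst. The gamma run, charged with 0.120 M of target, had added 0.1943 M by 29 min, close to the 0.1926 M of zeta, so I booked no penalty for target present.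

I booked each mole of partner into target and split the time into two entries:

time = target made / full speed + tenfold time × powers of ten the partner has fallen

Two zeta readings, at 8.0 min and 29 min, gave me a partner level of 0.0350 M where the speed falls to half of full, and a full speed of 0.0106 M min⁻¹. Together they gave the tenfold time, the minutes my rule adds for each factor of ten by which the leftover partner falls at this catalyst charge: 7.58 min.

The alpha flask has the catalyst charge of zeta, so its books ran:

partner charged: 0.0800 M
time to book it at full speed: 7.53 min
time remaining: 21.5 min
powers of ten fallen in that time: 2.83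
partner left: 1.18 × 10⁻⁴ M
target: 32.0% of the starting material

The forecast gave an order of 0.99 (0.9 to 1.08) and 31.9% (30.5% to 32%), close to my figure, saying “Partner is essentially exhausted”.

The flask gave an order of 1.0 and 31.7% in the alpha run.

    free catalyst + starting material → catalyst-substrate complex (156.0 L mol⁻¹ min⁻¹)
    catalyst-substrate complex + partner → loaded catalyst (144.0 L mol⁻¹ min⁻¹)
    loaded catalyst → target + free catalyst (250.2 min⁻¹)
    2 partner ⇌ idle reagent dimer, settled at all times (80.80 L mol⁻¹)
    catalyst-substrate complex + starting material ⇌ doubly bound catalyst, settled at all times (6.100 L mol⁻¹)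

That leaves 6.56 × 10⁻⁴ M of the alpha partner charge not turned into target at 29 min, more than my 1.18 × 10⁻⁴ M. The apparent order in partner early in the zeta run was 0.53, above the 0.149 my rule gives there. In the epsilon run the tenfold time stretches to 15.2 min, and the same two entries put 0.125 M of target at 30.0 min, where the flask reached it at 30.6 min.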